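**Plan**
- Retrosynthetic cuts: first the two aryl O–CH3 bonds, then two helper C3–CO2Me bonds, then C2–C3 and C5–N1 of the lactam together. This leaves benzyl isocyanate 7 and cyclopropane-1,1-diester 8; 7 goes back by a Curtius rearrangement and three C–Br cuts to homoveratric acid 1.
- Enabling feature: N1–C2(=O) of the pyrrolidinone is an isocyanate N=C=O unit, and C3–C4–C5 is a cyclopropane. Two temporary ester groups on C3 make C3 a masked malonate nucleophile and C5 a masked electrophile, and ring strain drives the opening.
- Forward order: the arene is fully brominated first, then N=C=O is installed, then the only ring built in the route (the pyrrolidinone) arises in one (3+2) annulation, then the esters are removed and the catechol is unveiled.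
- Stereochemistry: the target has no stereocentre; the one stereocentre passed on the way (C3 of monoester 12) is racemic and is erased.

Key step: step 3

Remark: the target is achiral, so the "single enantiomer" is the compound itself and no stereocontrol is required.

**Step 1**
Reactants: 1 (3,4-dimethoxyphenyl)acetic acid (homoveratric acid)
Product: 4 2-(2,3,6-tribromo-4,5-dimethoxyphenyl)acetic acid, via monobromo acid 2 (not isolated), via dibromo acid 3 (not isolated)
Conditions: Br2 (4 equiv), Fe powder (cat.), CH2Cl2/AcOH, 0 → 40 °C, dark; aq. NaHSO3
Reagents that add atoms: bromine, BrBr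
Why: Electrophilic aromatic bromination: the first bromine should enter para to the 3-methoxy group (2), FeBr3 formed in the flask should then push bromine into the two remaining positions ortho to the methoxy groups (3, then 4), no regiochemical choice is needed because all three free ring positions are to be filled, and the dark, radical-free conditions should leave the benzylic CH2 alone.

**Step 2**
Reactants: 4 2-(2,3,6-tribromo-4,5-dimethoxyphenyl)acetic acid
Product: 7 2,3,6-tribromo-4,5-dimethoxybenzyl isocyanate, via acid chloride 5 (not isolated), via acyl azide 6 (not isolated)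
Conditions: (COCl)2, cat. DMF, CH2Cl2, 0 °C → rt, evaporate; TMSN3, toluene, rt → 90 °C; evaporate
Reagents that add atoms: azidotrimethylsilane, C[Si](C)(C)N=[N+]=[N-]
Why: Curtius rearrangement: azide converts acid chloride 5 into acyl azide 6, which on heating loses N2 with concerted 1,2-shift of the benzylic carbon to nitrogen, and with no nucleophile present the isocyanate 7 should survive and be freed of the volatile by-products by evaporation.

**Step 3**
Reactants: 7 2,3,6-tribromo-4,5-dimethoxybenzyl isocyanate; 8 dimethyl cyclopropane-1,1-dicarboxylate
Product: 11 dimethyl 2-oxo-1-(2,3,6-tribromo-4,5-dimethoxybenzyl)pyrrolidine-3,3-dicarboxylate, via iodoethylmalonate magnesium enolate 9 (not isolated), via open-chain magnesium amidate 10 (not isolated)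
Conditions: MgI2 (1 equiv), 8 (1.5 equiv), THF, 75 °C, sealed tube, Ar
Reagents that add atoms: none
Why: Proposed new method: Mg(II) chelates the geminal diester of 8 and iodide opens the strained three-membered ring by SN2 attack at one of its two equivalent CH2 groups (homo-conjugate addition, driven by release of the cyclopropane ring strain) to give the γ-iodo magnesium malonate enolate 9, whose carbon adds to the sp carbon of isocyanate 7 (new C3–C2 bond) to give amidate 10, and the amidate nitrogen then displaces iodide (new C5–N1 bond), returning MgI2, so that all atoms of both partners end up in 11. The closest known reaction types are the Lewis-acid-mediated formal (3+2) cycloaddition of donor-substituted cyclopropane-1,1-diesters with isocyanates to γ-lactams and the MgI2-promoted ring expansion of activated cyclopropanes with imines and nitrones, which extends to cyclopropane-1,1-diesters that lack a donor; what is new is the union of a donor-free cyclopropane-1,1-diester with an isocyanate under iodide activation. The pyrrolidinone ring closes in a 5-exo-tet mode at nitrogen. No stereocentre is formed, and because the two ring CH2 groups of 8 are equivalent the opening raises no regiochemical question. The step needs C- over O-carbamoylation of the enolate and N- over O-alkylation of the ambident amidate: O-carbamoylation is reversible whereas the C-adduct is trapped by ring closure, and an O-closed iminolactone would be reopened by iodide at its O–CH2 carbon and so funnelled to the more stable lactam. The aryl bromides and methyl ethers should be inert to MgI2 at this temperature.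

**Step 4**
Reactants: 11 dimethyl 2-oxo-1-(2,3,6-tribromo-4,5-dimethoxybenzyl)pyrrolidine-3,3-dicarboxylate
Product: 13 1-(2,3,6-tribromo-4,5-dimethoxybenzyl)pyrrolidin-2-one, via lactam monoester 12 (not isolated)
Conditions: LiCl (5 equiv), H2O (5 equiv), DMSO, 150 → 165 °C
Reagents that add atoms: none
Why: Krapcho dealkoxycarbonylation, run twice in one flask: chloride attacks the ester O-methyl group by SN2, the carboxylate loses CO2 to an enolate stabilised by the remaining ester and the lactam carbonyl (first loss, to 12) or by the lactam carbonyl alone (second, slower loss, as is usual for 3-alkoxycarbonyl lactams), and water protonates it, while aryl bromides, aryl methyl ethers and the N-benzyl lactam should not react with chloride.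

**Step 5**
Reactants: 13 1-(2,3,6-tribromo-4,5-dimethoxybenzyl)pyrrolidin-2-one
Product: 15 1-(2,3,6-tribromo-4,5-dihydroxybenzyl)pyrrolidin-2-one (target), via cyclic aryl bromoboronate 14 (not isolated)
Conditions: BBr3 (4 equiv), CH2Cl2, −78 °C → rt; ice/H2O, Ar
Reagents that add atoms: none
Why: Lewis-acid cleavage of aryl methyl ethers: BBr3 binds each ether oxygen and bromide removes the methyl group by SN2 to give the cyclic bromoboronate 14, which water hydrolyses to the catechol, and the lactam (only reversibly complexed) and the three aryl bromides should be untouched at or below room temperature.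

**Compound list**
1 | (3,4-dimethoxyphenyl)acetic acid (homoveratric acid) | COc1ccc(CC(=O)O)cc1OC | starting material
2 | 2-(2-bromo-4,5-dimethoxyphenyl)acetic acid | OC(=O)Cc1cc(OC)c(OC)cc1Br | intermediate
3 | 2-(2,3-dibromo-4,5-dimethoxyphenyl)acetic acid (drawn as this isomer; the 2,6-dibromo-3,4-dimethoxy isomer would converge on the same product) | OC(=O)Cc1cc(OC)c(OC)c(Br)c1Br | intermediate
4 | 2-(2,3,6-tribromo-4,5-dimethoxyphenyl)acetic acid | OC(=O)Cc1c(Br)c(OC)c(OC)c(Br)c1Br | intermediate
5 | 2-(2,3,6-tribromo-4,5-dimethoxyphenyl)acetyl chloride | ClC(=O)Cc1c(Br)c(OC)c(OC)c(Br)c1Br | intermediate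
6 | 2-(2,3,6-tribromo-4,5-dimethoxyphenyl)acetyl azide | [N-]=[N+]=NC(=O)Cc1c(Br)c(OC)c(OC)c(Br)c1Br | intermediate
7 | 2,3,6-tribromo-4,5-dimethoxybenzyl isocyanate | O=C=NCc1c(Br)c(OC)c(OC)c(Br)c1Br | intermediate
8 | dimethyl cyclopropane-1,1-dicarboxylate | COC(=O)C1(CC1)C(=O)OC | starting material
9 | iodomagnesium enolate of dimethyl 2-(2-iodoethyl)malonate | COC(=O)C(CCI)=C(OC)O[Mg]I | intermediate
10 | N-iodomagnesio amidate of dimethyl 2-(2-iodoethyl)-2-[(2,3,6-tribromo-4,5-dimethoxybenzyl)carbamoyl]malonate | COC(=O)C(CCI)(C(=O)OC)C(=O)N([Mg]I)Cc1c(Br)c(OC)c(OC)c(Br)c1Br | intermediate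
11 | dimethyl 2-oxo-1-(2,3,6-tribromo-4,5-dimethoxybenzyl)pyrrolidine-3,3-dicarboxylate | COC(=O)C1(C(=O)OC)CCN(Cc2c(Br)c(OC)c(OC)c(Br)c2Br)C1=O | intermediate
12 | methyl 2-oxo-1-(2,3,6-tribromo-4,5-dimethoxybenzyl)pyrrolidine-3-carboxylate (racemic) | COC(=O)C1CCN(Cc2c(Br)c(OC)c(OC)c(Br)c2Br)C1=O | intermediate
13 | 1-(2,3,6-tribromo-4,5-dimethoxybenzyl)pyrrolidin-2-one | O=C1CCCN1Cc1c(Br)c(OC)c(OC)c(Br)c1Br | intermediate
14 | 1-[(2,4,5,7-tetrabromo-1,3,2-benzodioxaborol-6-yl)methyl]pyrrolidin-2-one, numbered from B-2 (cyclic B-bromo boronate of the catechol) | O=C1CCCN1Cc1c(Br)c2OB(Br)Oc2c(Br)c1Br | intermediate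
15 | 1-(2,3,6-tribromo-4,5-dihydroxybenzyl)pyrrolidin-2-one | O=C1CCCN1Cc1c(Br)c(O)c(O)c(Br)c1Br | target

**Step count and risks**
Total step count: 5. Longest linear sequence: 5 steps (1 → 15; 8 is bought and enters at step 3).

Steps most likely to fail:

1. Step 3 (proposed new method). The ring-opening equilibrium may supply too little open enolate, the isocyanate may be consumed by iodide- or magnesium-promoted oligomerisation, or closure may occur at oxygen without later equilibration. Premature loss of one ester under MgI2 would be harmless, since step 4 removes both. Fallback with known chemistry, setting out from 7 and returning at 13 (steps 3 and 4 are both bypassed): 7 is hydrolysed (aq. HCl, THF, 60 °C, then NaOH) to (2,3,6-tribromo-4,5-dimethoxyphenyl)methanamine F1. F1 is acylated with 4-chlorobutanoyl chloride (Et3N, CH2Cl2, 0 °C) to 4-chloro-N-(2,3,6-tribromo-4,5-dimethoxybenzyl)butanamide F2. Intramolecular N-alkylation of F2 (KOtBu, THF, 0 °C → rt, 5-exo-tet) should give 13.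

2. Step 1. The third bromination may stall on the deactivated, crowded ring, and forcing it may bring ether cleavage by HBr or bromination of the side-chain CH2. Fallback setting out from 1 and returning at 4: the ethers are removed first (BBr3, CH2Cl2) to give (3,4-dihydroxyphenyl)acetic acid F3. The free catechol, far more activated than its dimethyl ether, is brominated at all three free positions (Br2, AcOH, rt) to 2-(2,3,6-tribromo-4,5-dihydroxyphenyl)acetic acid F4. Exhaustive methylation (MeI, K2CO3, DMF) gives methyl 2-(2,3,6-tribromo-4,5-dimethoxyphenyl)acetate F5, and saponification (LiOH, THF/H2O) returns to 4.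

3. Step 4. The second dealkoxycarbonylation may stall at the monoester, and prolonged heating in DMSO may cause decomposition. Fallback setting out from 12 (isolated by stopping the reaction at about 130 °C after the first, fast loss) and returning at 13: saponification (LiOH, THF/H2O, rt, then dilute HCl) gives 2-oxo-1-(2,3,6-tribromo-4,5-dimethoxybenzyl)pyrrolidine-3-carboxylic acid F6. Thermal decarboxylation of this β-amido acid through a cyclic six-membered transition state (o-dichlorobenzene, 160 °C) should give 13.

**Further compounds**
F1 | step 3 | (2,3,6-tribromo-4,5-dimethoxyphenyl)methanamine | NCc1c(Br)c(OC)c(OC)c(Br)c1Br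
F2 | step 3 | 4-chloro-N-(2,3,6-tribromo-4,5-dimethoxybenzyl)butanamide | ClCCCC(=O)NCc1c(Br)c(OC)c(OC)c(Br)c1Br
F3 | step 1 | (3,4-dihydroxyphenyl)acetic acid | OC(=O)Cc1ccc(O)c(O)c1
F4 | step 1 | 2-(2,3,6-tribromo-4,5-dihydroxyphenyl)acetic acid | OC(=O)Cc1c(Br)c(O)c(O)c(Br)c1Br
F5 | step 1 | methyl 2-(2,3,6-tribromo-4,5-dimethoxyphenyl)acetate | COC(=O)Cc1c(Br)c(OC)c(OC)c(Br)c1Br
F6 | step 4 | 2-oxo-1-(2,3,6-tribromo-4,5-dimethoxybenzyl)pyrrolidine-3-carboxylic acid | OC(=O)C1CCN(Cc2c(Br)c(OC)c(OC)c(Br)c2Br)C1=O
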